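## Retrosynthetic overview

1. The target comes from global desilylation of its tetrakis-TBS ether; the acrylic acid is made late from a C12 allylic alcohol (MnO2, then NaClO2) that a lipase frees from its acetate.
2. The C8 ester is made by Yamaguchi coupling of the core C8 alcohol with (3R)-3,4-bis(silyloxy)-2-methylidenebutanoic acid, whose stereocentre comes from a ketoreductase reduction of ethyl 4-chloroacetoacetate.
3. The core diol comes from i-Bu2AlH opening of a cis-fused α-methylene γ-lactone, made from a butenolide (intramolecular Horner–Wadsworth–Emmons, then copper hydride 1,4-reduction, which sets C7).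
4. The butenolide precursor, a 6β-silyloxy-8β-hydroxy C7 ketone, comes from Rubottom oxidation and enolate hydroxylation of a Diels–Alder adduct.
5. Ring order: the cyclohexene ring is formed first, by a catalytic asymmetric Diels–Alder reaction of a 2-silyloxy triene with methacrolein (sets C10 and C5; formyl becomes vinyl); the γ-lactone is a temporary second ring, closed and later reduced open.

Assumption: the (R)-oxazaborolidinium catalyst of step 5 is taken to give the (1R,2R) aldehyde 8 (its usual sense of induction with 2-substituted acroleins); if the opposite sense is found, the commercially available enantiomeric catalyst is used.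

Conventions: TBS = tert-butyldimethylsilyl. Ring atoms carry elemane numbers: C10 (quaternary; CH3 and vinyl), C9 (CH2), C8, C7, C6, C5; C11/C12/C13 are the three carbons on C7 (C12 = carbonyl or carbinol carbon). β = ring face of the C10 methyl group, α = the opposite face. The target is 10β-methyl, 10α-vinyl, 5α-side chain, 6β-OH, 7β-acrylic acid, 8β-acyloxy.

## Route

Step 1
Reactants: 1 2-methylidenepropane-1,3-diol
Product: 2 2-[(TBS-oxy)methyl]prop-2-en-1-ol
Conditions: TBSCl (0.35 equiv; diol in excess), imidazole, THF, 0 °C → rt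
Reagents that add atoms: tert-butyldimethylsilyl chloride, CC(C)(C)[Si](C)(C)Cl
Why: Statistical monosilylation of a symmetrical diol used in excess gives the mono-ether; no stereocentre is involved.

Step 2
Reactants: 2 2-[(TBS-oxy)methyl]prop-2-en-1-ol
Product: 3 2-[(TBS-oxy)methyl]prop-2-enal
Conditions: MnO2, CH2Cl2, rt
Reagents that add atoms: none
Why: MnO2 oxidation of an allylic alcohol gives the enal and leaves the silyl ether untouched.

Step 3
Reactants: 3 2-[(TBS-oxy)methyl]prop-2-enal; 4 1-(triphenylphosphoranylidene)propan-2-one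
Product: 5 (3E)-5-[(TBS-oxy)methyl]hexa-3,5-dien-2-one
Conditions: CH2Cl2, rt
Reagents that add atoms: none
Why: Wittig olefination with a stabilised acetonyl ylide gives the (E)-dienone selectively.

Step 4
Reactants: 5 (3E)-5-[(TBS-oxy)methyl]hexa-3,5-dien-2-one
Product: 6 (3E)-2-(TBS-oxy)-5-[(TBS-oxy)methyl]hexa-1,3,5-triene
Conditions: TBSOTf, Et3N, CH2Cl2, −78 → 0 °C
Reagents that add atoms: tert-butyldimethylsilyl trifluoromethanesulfonate, CC(C)(C)[Si](C)(C)OS(=O)(=O)C(F)(F)F
Why: Soft enolisation (silyl triflate and amine) of the methyl ketone, its only enolisable position, gives the 2-silyloxy triene.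

Step 5
Reactants: 6 (3E)-2-(TBS-oxy)-5-[(TBS-oxy)methyl]hexa-1,3,5-triene; 7 methacrolein
Product: 8 (1R,2R)-1-methyl-4-(TBS-oxy)-2-[3-(TBS-oxy)prop-1-en-2-yl]cyclohex-3-ene-1-carbaldehyde (formyl cis to the C5 side chain)
Conditions: (R)-1-(2-methylphenyl)-3,3-diphenyltetrahydro-1H,3H-pyrrolo[1,2-c][1,3,2]oxazaborole (20 mol %), HN(SO2CF3)2 (20 mol %), CH2Cl2, −78 °C
Reagents that add atoms: none
Why: Catalytic asymmetric Diels–Alder reaction in which the electron-rich silyloxy diene unit bonds through its CH2 terminus to the β-carbon of the catalyst-bound s-trans methacrolein via the formyl-endo transition state, so that C10 and C5 are set together with formyl cis to the C5 chain, the oxazaborolidinium shielding one enal face.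

Step 6
Reactants: 8 (1R,2R)-1-methyl-4-(TBS-oxy)-2-[3-(TBS-oxy)prop-1-en-2-yl]cyclohex-3-ene-1-carbaldehyde
Product: 9 5α-[3-(TBS-oxy)prop-1-en-2-yl]-10β-methyl-7-(TBS-oxy)-10α-vinylcyclohex-6-ene
Conditions: Ph3PCH3Br, KOtBu, THF, 0 °C → rt
Reagents that add atoms: methyltriphenylphosphonium bromide, C[P+](c1ccccc1)(c1ccccc1)c1ccccc1.[Br-]
Why: Wittig methylenation of the non-enolisable neopentyl aldehyde turns the α-formyl group into the 10α-vinyl group without touching the silyl enol ether.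

Step 7
Reactants: 9 5α-[3-(TBS-oxy)prop-1-en-2-yl]-10β-methyl-7-(TBS-oxy)-10α-vinylcyclohex-6-ene
Product: 11 6β-(TBS-oxy) C7 ketone, via silyloxy epoxide 10 (not isolated)
Conditions: mCPBA (1.05 equiv), NaHCO3, CH2Cl2, −20 → 0 °C
Reagents that add atoms: 3-chloroperbenzoic acid, OOC(=O)c1cccc(Cl)c1
Why: Rubottom oxidation, in which the silyl enol ether (the most electron-rich alkene) is epoxidised anti to the adjacent C5 chain and the axial 10α-vinyl group and then opens with 1,4-silyl shift to the 6β-silyloxy ketone, also the thermodynamic (trans-diequatorial) epimer.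

Step 8
Reactants: 11 6β-(TBS-oxy) C7 ketone
Product: 13 8β-hydroxy-6β-(TBS-oxy) C7 ketone, via potassium enolate 12 (not isolated)
Conditions: KN(SiMe3)2, THF, −78 °C; 3-phenyl-2-(phenylsulfonyl)oxaziridine, −78 °C; AcOH quench at −78 °C
Reagents that add atoms: 3-phenyl-2-(phenylsulfonyl)oxaziridine, O=S(=O)(c1ccccc1)N1OC1c1ccccc1
Why: Kinetic deprotonation at the unhindered C8 methylene (away from the α-silyloxy carbon) and Davis oxaziridine hydroxylation from the face opposite the axial 10α-vinyl group give the equatorial 8β-alcohol.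

Step 9
Reactants: 13 8β-hydroxy-6β-(TBS-oxy) C7 ketone; 14 (diethoxyphosphoryl)acetic acid
Product: 15 8β-[(diethoxyphosphoryl)acetoxy]-6β-(TBS-oxy) C7 ketone
Conditions: DCC, 4-(dimethylamino)pyridine (cat.), CH2Cl2, 0 °C → rt
Reagents that add atoms: none
Why: Steglich esterification of the secondary α-ketol proceeds without change at any stereocentre.

Step 10
Reactants: 15 8β-[(diethoxyphosphoryl)acetoxy]-6β-(TBS-oxy) C7 ketone
Product: 16 butenolide (7(11)-en-8β,12-olide; 6β-OTBS)
Conditions: NaH (1.05 equiv), THF, 0 °C → rt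
Reagents that add atoms: none
Why: Intramolecular Horner–Wadsworth–Emmons olefination of the C7 ketone closes the butenolide, the temporary second ring.

Step 11
Reactants: 16 butenolide (7(11)-en-8β,12-olide; 6β-OTBS)
Product: 17 cis-fused lactone (7αH-8β,12-olide; 6β-OTBS)
Conditions: Cu(OAc)2·H2O (5 mol %), 1,2-bis(diphenylphosphino)benzene (5 mol %), (EtO)2MeSiH, t-BuOH, toluene, rt
Reagents that add atoms: none
Why: Phosphine-ligated copper hydride 1,4-reduction leaves the isolated alkenes alone and delivers hydride to C7 from the α face (syn to H-6 and H-8), because the planar lactone enolate can only be cis-fused, so C7 is set with C11 β.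

Step 12
Reactants: 17 cis-fused lactone (7αH-8β,12-olide; 6β-OTBS)
Product: 19 11-[(dimethylamino)methyl] lactone, via lithium enolate 18 (not isolated)
Conditions: LiN(i-Pr)2, THF, −78 °C; CH2=NMe2+ I−, −78 → 0 °C
Reagents that add atoms: N,N-dimethylmethyleneiminium iodide, C=[N+](C)C.[I-]
Why: Mannich reaction of the lactone enolate with Eschenmoser's salt on the convex face creates a C11 centre that is removed in the next step.

Step 13
Reactants: 19 11-[(dimethylamino)methyl] lactone
Product: 21 α-methylene lactone (11(13)-en-8β,12-olide; 6β-OTBS), via trimethylammonium iodide 20 (not isolated)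
Conditions: MeI, MeOH, rt; then NaHCO3, CH2Cl2/H2O, rt
Reagents that add atoms: none
Why: Exhaustive N-methylation followed by E1cB (Hofmann-type) elimination gives the exocyclic methylene lactone.

Step 14
Reactants: 21 α-methylene lactone (11(13)-en-8β,12-olide; 6β-OTBS)
Product: 22 diol (8β-OH; 7β-(3-hydroxyprop-1-en-2-yl); 6β-OTBS)
Conditions: i-Bu2AlH (4 equiv), CH2Cl2, −78 → 0 °C
Reagents that add atoms: none
Why: 1,2-Reduction of the lactone through the lactol gives the 1,4-diol, freeing the C8 hydroxyl and the C12 allylic alcohol without conjugate reduction.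

Step 15
Reactants: 22 diol (8β-OH; 7β-(3-hydroxyprop-1-en-2-yl); 6β-OTBS)
Product: 23 C12 primary acetate (8β-OH free)
Conditions: lipase (serine hydrolase; lipase B from Candida antarctica, immobilised), vinyl acetate, t-BuOMe, 30 °C
Reagents that add atoms: vinyl acetate, C=COC(C)=O
Why: Lipase-catalysed irreversible transesterification acetylates only the unhindered primary allylic alcohol and leaves the hindered secondary C8 hydroxyl free.

Step 16
Reactants: 24 ethyl 4-chloro-3-oxobutanoate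
Product: 25 ethyl (3R)-4-chloro-3-hydroxybutanoate
Conditions: ketoreductase ((R)-selective NADPH-dependent carbonyl reductase, an oxidoreductase), nicotinamide adenine dinucleotide phosphate (cat.), i-PrOH, phosphate buffer pH 6.5, 30 °C
Reagents that add atoms: none
Why: Enzymatic asymmetric ketone reduction with isopropanol as terminal reductant sets the (R) carbinol centre of the side chain under control of the enzyme active site.

Step 17
Reactants: 25 ethyl (3R)-4-chloro-3-hydroxybutanoate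
Product: 26 (4R)-4-hydroxyoxolan-2-one
Conditions: H2O, HCl (cat.), 90 °C
Reagents that add atoms: water, O
Why: Ester hydrolysis and 5-exo-tet displacement of the primary chloride by the carboxyl group give the lactone with the stereocentre untouched.

Step 18
Reactants: 26 (4R)-4-hydroxyoxolan-2-one
Product: 28 (3R,4R)-3-[(dimethylamino)methyl]-4-hydroxyoxolan-2-one, via dilithium dianion 27 (not isolated)
Conditions: LiN(i-Pr)2 (2.2 equiv), THF, −78 → −40 °C; CH2=NMe2+ I−, −78 → −20 °C; AcOH quench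
Reagents that add atoms: N,N-dimethylmethyleneiminium iodide, C=[N+](C)C.[I-]
Why: Fráter–Seebach-type dianion chemistry, in which the alkoxide enolate does not β-eliminate and is aminomethylated anti to the alkoxide (trans product; the new centre is removed in the next step).

Step 19
Reactants: 28 (3R,4R)-3-[(dimethylamino)methyl]-4-hydroxyoxolan-2-one
Product: 30 (4R)-4-hydroxy-3-methylideneoxolan-2-one, via trimethylammonium iodide 29 (not isolated)
Conditions: MeI, MeOH, rt; then NaHCO3, CH2Cl2/H2O, rt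
Reagents that add atoms: none
Why: Quaternisation and E1cB elimination give the α-methylene lactone without touching the carbinol centre.

Step 20
Reactants: 30 (4R)-4-hydroxy-3-methylideneoxolan-2-one
Product: 33 (3R)-3,4-bis(TBS-oxy)-2-methylidenebutanoic acid, via lithium carboxylate 31 (not isolated), via tris-TBS ester 32 (not isolated)
Conditions: LiOH (1.0 equiv), THF/H2O, 0 °C; evaporate; TBSCl (4 equiv), imidazole, DMF, rt; then K2CO3 (cat.), MeOH/H2O, 0 °C, work-up at pH 4
Reagents that add atoms: lithium hydroxide, [Li+].[OH-]; tert-butyldimethylsilyl chloride, CC(C)(C)[Si](C)(C)Cl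
Why: Saponification of the lactone, persilylation and selective hydrolysis of the labile silyl ester give the protected acid with the stereocentre unchanged.

Step 21
Reactants: 23 C12 primary acetate (8β-OH free); 33 (3R)-3,4-bis(TBS-oxy)-2-methylidenebutanoic acid
Product: 35 8β-O-[(3R)-3,4-bis(TBS-oxy)-2-methylidenebutanoyl] ester (C12 acetate), via mixed anhydride 34 (not isolated)
Conditions: 2,4,6-trichlorobenzoyl chloride, Et3N, THF, rt; then 23, 4-(dimethylamino)pyridine, toluene, 40 °C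
Reagents that add atoms: none
Why: Yamaguchi esterification through the mixed anhydride acylates the hindered equatorial C8 hydroxyl with retention at every stereocentre.

Step 22
Reactants: 35 8β-O-[(3R)-3,4-bis(TBS-oxy)-2-methylidenebutanoyl] ester (C12 acetate)
Product: 36 C12 allylic alcohol
Conditions: lipase (serine hydrolase; lipase B from Candida antarctica, immobilised), n-BuOH, t-BuOMe, 35 °C
Reagents that add atoms: none
Why: Lipase-catalysed alcoholysis removes only the primary acetate under neutral conditions, where the hindered secondary acrylate ester and the silyl ethers are not substrates.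

Step 23
Reactants: 36 C12 allylic alcohol
Product: 37 C12 aldehyde (2-substituted acrolein)
Conditions: MnO2, CH2Cl2, rt
Reagents that add atoms: none
Why: MnO2 oxidises the only free (allylic) alcohol to the enal.

Step 24
Reactants: 37 C12 aldehyde (2-substituted acrolein)
Product: 38 acrylic acid (tetrakis-TBS ether of the target)
Conditions: NaClO2, NaH2PO4, 2-methylbut-2-ene, t-BuOH/H2O, 0 °C → rt
Reagents that add atoms: sodium chlorite, [Na+].[O-]Cl=O
Why: Pinnick oxidation converts the enal into the acrylic acid while the hypochlorite scavenger protects the alkenes.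

Step 25
Reactants: 38 acrylic acid (tetrakis-TBS ether of the target)
Product: 39 target, 2-[(1S,2S,3S,4S,6R)-6-{[(3R)-3,4-dihydroxy-2-methylidenebutanoyl]oxy}-4-ethenyl-2-hydroxy-3-(3-hydroxyprop-1-en-2-yl)-4-methylcyclohexyl]prop-2-enoic acid
Conditions: HF·pyridine, pyridine, THF, 0 °C → rt; work-up buffered at pH 5
Reagents that add atoms: none
Why: Buffered fluoride desilylation removes all four TBS ethers under mildly acidic, non-basic conditions that avoid acyl migration and translactonisation of the side-chain ester.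

## Compound list

1 | 2-methylidenepropane-1,3-diol | C=C(CO)CO | starting material
2 | 2-[(TBS-oxy)methyl]prop-2-en-1-ol | C=C(CO)CO[Si](C)(C)C(C)(C)C | intermediate
3 | 2-[(TBS-oxy)methyl]prop-2-enal | C=C(C=O)CO[Si](C)(C)C(C)(C)C | intermediate
4 | 1-(triphenylphosphoranylidene)propan-2-one | CC(=O)C=P(c1ccccc1)(c1ccccc1)c1ccccc1 | starting material
5 | (3E)-5-[(TBS-oxy)methyl]hexa-3,5-dien-2-one | CC(=O)/C=C/C(=C)CO[Si](C)(C)C(C)(C)C | intermediate
6 | (3E)-2-(TBS-oxy)-5-[(TBS-oxy)methyl]hexa-1,3,5-triene | C=C(O[Si](C)(C)C(C)(C)C)/C=C/C(=C)CO[Si](C)(C)C(C)(C)C | intermediate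
7 | methacrolein (2-methylprop-2-enal) | CC(=C)C=O | starting material
8 | (1R,2R)-1-methyl-4-(TBS-oxy)-2-[3-(TBS-oxy)prop-1-en-2-yl]cyclohex-3-ene-1-carbaldehyde | O=C[C@]1(C)CCC(O[Si](C)(C)C(C)(C)C)=C[C@@H]1C(=C)CO[Si](C)(C)C(C)(C)C | intermediate
9 | 5α-[3-(TBS-oxy)prop-1-en-2-yl]-10β-methyl-7-(TBS-oxy)-10α-vinylcyclohex-6-ene | C=C[C@]1(C)CCC(O[Si](C)(C)C(C)(C)C)=C[C@@H]1C(=C)CO[Si](C)(C)C(C)(C)C | intermediate
10 | 6β,7β-epoxy-7α-(TBS-oxy) compound (silyloxy epoxide) | C=C[C@]1(C)CC[C@@]2(O[Si](C)(C)C(C)(C)C)O[C@H]2[C@@H]1C(=C)CO[Si](C)(C)C(C)(C)C | intermediate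
11 | 6β-(TBS-oxy)-5α-[3-(TBS-oxy)prop-1-en-2-yl]-10β-methyl-10α-vinylcyclohexan-7-one | C=C[C@]1(C)CCC(=O)[C@@H](O[Si](C)(C)C(C)(C)C)[C@@H]1C(=C)CO[Si](C)(C)C(C)(C)C | intermediate
12 | potassium C7(C8)-enolate of 11 | C=C[C@]1(C)CC=C([O-])[C@@H](O[Si](C)(C)C(C)(C)C)[C@@H]1C(=C)CO[Si](C)(C)C(C)(C)C.[K+] | intermediate
13 | 8β-hydroxy-6β-(TBS-oxy) C7 ketone | C=C[C@]1(C)C[C@@H](O)C(=O)[C@@H](O[Si](C)(C)C(C)(C)C)[C@@H]1C(=C)CO[Si](C)(C)C(C)(C)C | intermediate
14 | (diethoxyphosphoryl)acetic acid | CCOP(=O)(CC(=O)O)OCC | starting material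
15 | 8β-[(diethoxyphosphoryl)acetoxy]-6β-(TBS-oxy) C7 ketone | C=C[C@]1(C)C[C@@H](OC(=O)CP(=O)(OCC)OCC)C(=O)[C@@H](O[Si](C)(C)C(C)(C)C)[C@@H]1C(=C)CO[Si](C)(C)C(C)(C)C | intermediate
16 | butenolide (7(11)-en-8β,12-olide; 6β-OTBS) | C=C[C@]1(C)C[C@@H](O2)C(=CC2=O)[C@@H](O[Si](C)(C)C(C)(C)C)[C@@H]1C(=C)CO[Si](C)(C)C(C)(C)C | intermediate
17 | cis-fused lactone (7αH-8β,12-olide; 6β-OTBS) | C=C[C@]1(C)C[C@@H](O2)[C@@H](CC2=O)[C@@H](O[Si](C)(C)C(C)(C)C)[C@@H]1C(=C)CO[Si](C)(C)C(C)(C)C | intermediate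
18 | lithium enolate of lactone 17 | C=C[C@]1(C)C[C@@H](O2)[C@@H](C=C2[O-])[C@@H](O[Si](C)(C)C(C)(C)C)[C@@H]1C(=C)CO[Si](C)(C)C(C)(C)C.[Li+] | intermediate
19 | 11-[(dimethylamino)methyl] lactone (aminomethyl cis to H-7) | C=C[C@]1(C)C[C@@H](O2)[C@@H]([C@@H](CN(C)C)C2=O)[C@@H](O[Si](C)(C)C(C)(C)C)[C@@H]1C(=C)CO[Si](C)(C)C(C)(C)C | intermediate
20 | trimethylammonium iodide of 19 | C=C[C@]1(C)C[C@@H](O2)[C@@H]([C@@H](C[N+](C)(C)C)C2=O)[C@@H](O[Si](C)(C)C(C)(C)C)[C@@H]1C(=C)CO[Si](C)(C)C(C)(C)C.[I-] | intermediate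
21 | α-methylene lactone (11(13)-en-8β,12-olide; 6β-OTBS) | C=C[C@]1(C)C[C@@H](O2)[C@@H](C(=C)C2=O)[C@@H](O[Si](C)(C)C(C)(C)C)[C@@H]1C(=C)CO[Si](C)(C)C(C)(C)C | intermediate
22 | diol (8β-OH; 7β-(3-hydroxyprop-1-en-2-yl); 6β-OTBS) | C=C[C@]1(C)C[C@@H](O)[C@@H](C(=C)CO)[C@@H](O[Si](C)(C)C(C)(C)C)[C@@H]1C(=C)CO[Si](C)(C)C(C)(C)C | intermediate
23 | C12 primary acetate of 22 (8β-OH free) | C=C[C@]1(C)C[C@@H](O)[C@@H](C(=C)COC(C)=O)[C@@H](O[Si](C)(C)C(C)(C)C)[C@@H]1C(=C)CO[Si](C)(C)C(C)(C)C | intermediate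
24 | ethyl 4-chloro-3-oxobutanoate | CCOC(=O)CC(=O)CCl | starting material
25 | ethyl (3R)-4-chloro-3-hydroxybutanoate | CCOC(=O)C[C@@H](O)CCl | intermediate
26 | (4R)-4-hydroxyoxolan-2-one | O=C1C[C@@H](O)CO1 | intermediate
27 | dilithium alkoxide enolate of 26 | [O-]C1=C[C@@H]([O-])CO1.[Li+].[Li+] | intermediate
28 | (3R,4R)-3-[(dimethylamino)methyl]-4-hydroxyoxolan-2-one (trans) | O=C1[C@H](CN(C)C)[C@@H](O)CO1 | intermediate
29 | trimethylammonium iodide of 28 | O=C1[C@H](C[N+](C)(C)C)[C@@H](O)CO1.[I-] | intermediate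
30 | (4R)-4-hydroxy-3-methylideneoxolan-2-one | O=C1C(=C)[C@@H](O)CO1 | intermediate
31 | lithium (3R)-3,4-dihydroxy-2-methylidenebutanoate | [Li+].[O-]C(=O)C(=C)[C@@H](O)CO | intermediate
32 | TBS (3R)-3,4-bis(TBS-oxy)-2-methylidenebutanoate | CC(C)(C)[Si](C)(C)OC(=O)C(=C)[C@@H](O[Si](C)(C)C(C)(C)C)CO[Si](C)(C)C(C)(C)C | intermediate
33 | (3R)-3,4-bis(TBS-oxy)-2-methylidenebutanoic acid | OC(=O)C(=C)[C@@H](O[Si](C)(C)C(C)(C)C)CO[Si](C)(C)C(C)(C)C | intermediate
34 | mixed anhydride of 33 with 2,4,6-trichlorobenzoic acid | O=C(OC(=O)C(=C)[C@@H](O[Si](C)(C)C(C)(C)C)CO[Si](C)(C)C(C)(C)C)c1c(Cl)cc(Cl)cc1Cl | intermediate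
35 | 8β-O-[(3R)-3,4-bis(TBS-oxy)-2-methylidenebutanoyl] ester, C12 acetate, 6-O- and 15-O-TBS | C=C[C@]1(C)C[C@@H](OC(=O)C(=C)[C@@H](O[Si](C)(C)C(C)(C)C)CO[Si](C)(C)C(C)(C)C)[C@@H](C(=C)COC(C)=O)[C@@H](O[Si](C)(C)C(C)(C)C)[C@@H]1C(=C)CO[Si](C)(C)C(C)(C)C | intermediate
36 | C12 allylic alcohol of 35 | C=C[C@]1(C)C[C@@H](OC(=O)C(=C)[C@@H](O[Si](C)(C)C(C)(C)C)CO[Si](C)(C)C(C)(C)C)[C@@H](C(=C)CO)[C@@H](O[Si](C)(C)C(C)(C)C)[C@@H]1C(=C)CO[Si](C)(C)C(C)(C)C | intermediate
37 | C12 aldehyde (2-substituted acrolein) | C=C[C@]1(C)C[C@@H](OC(=O)C(=C)[C@@H](O[Si](C)(C)C(C)(C)C)CO[Si](C)(C)C(C)(C)C)[C@@H](C(=C)C=O)[C@@H](O[Si](C)(C)C(C)(C)C)[C@@H]1C(=C)CO[Si](C)(C)C(C)(C)C | intermediate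
38 | acrylic acid, tetrakis-TBS ether of the target | C=C[C@]1(C)C[C@@H](OC(=O)C(=C)[C@@H](O[Si](C)(C)C(C)(C)C)CO[Si](C)(C)C(C)(C)C)[C@@H](C(=C)C(=O)O)[C@@H](O[Si](C)(C)C(C)(C)C)[C@@H]1C(=C)CO[Si](C)(C)C(C)(C)C | intermediate
39 | 2-[(1S,2S,3S,4S,6R)-6-{[(3R)-3,4-dihydroxy-2-methylidenebutanoyl]oxy}-4-ethenyl-2-hydroxy-3-(3-hydroxyprop-1-en-2-yl)-4-methylcyclohexyl]prop-2-enoic acid | C=C[C@]1(C)C[C@@H](OC(=O)C(=C)[C@@H](O)CO)[C@@H](C(=C)C(=O)O)[C@@H](O)[C@@H]1C(=C)CO | target

## Totals and risks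

Total step count: 25. Longest linear sequence: 20 steps (steps 1–15 and 21–25); the side-chain acid takes 5 steps (16–20).

Step 5 is the step most likely to fail. The cycloaddition must choose the silyloxy diene unit, the correct orientation, one enal face and above all the formyl-endo mode, and 2-alkylacroleins can prefer formyl-exo. The fallback sets out from triene 6 (with diol 1 as the source of a new dienophile) and comes back at aldehyde 8. If the formyl group goes exo, the origin of the two C10 substituents is exchanged. Diol 1 is monoacetylated (Ac2O, pyridine, diol in excess) to 2-(hydroxymethyl)prop-2-en-1-yl acetate F1 and oxidised with MnO2 to 2-formylprop-2-en-1-yl acetate F2. The same cycloaddition of F2 with 6, using the (S)-catalyst, then places the acetoxymethyl group cis and the formyl group trans to the C5 chain, giving the exo adduct F3. The formyl group becomes the 10β-methyl group through the tosylhydrazone F4 (TsNHNH2, EtOH), which is reduced with catecholborane and then NaOAc·3H2O to the 10β-methyl acetate F5. i-Bu2AlH at −78 °C removes the acetate to give the 10α-hydroxymethyl compound F6, and Dess–Martin oxidation of F6 gives 8.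

Step 8 is the second risk: enolisation on the wrong side, silyl migration to the new alkoxide or an α-ketol shift would spoil it. The fallback sets out from ketone 11 and comes back at hydroxy ketone 13, using enamine instead of enolate chemistry. L-Proline-catalysed α-aminoxylation of 11 with nitrosobenzene takes place at the unhindered C8 methylene under catalyst control and gives the 8β-(anilinooxy) ketone F7. Zn in AcOH then cleaves the N–O bond to give 13.

Step 25 is the third risk: with the free acid present, desilylation may trigger lactonisation onto the cis C6 hydroxyl or acyl shifts. The fallback sets out from acid 38 and comes back at target 39, masking the acid first. Allyl bromide and KHCO3 in DMF give the allyl ester F8. HF·pyridine then gives the desilylated allyl ester F9. Pd(PPh3)4 (zerovalent palladium, catalytic) with morpholine in THF removes the allyl group under neutral conditions and gives 39.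

## Further compounds

F1 | step 5 | 2-(hydroxymethyl)prop-2-en-1-yl acetate | CC(=O)OCC(=C)CO
F2 | step 5 | 2-formylprop-2-en-1-yl acetate | CC(=O)OCC(=C)C=O
F3 | step 5 | exo adduct: 10α-(acetoxymethyl)-10β-formyl-5α-[3-(TBS-oxy)prop-1-en-2-yl]-7-(TBS-oxy)cyclohex-6-ene | CC(=O)OC[C@]1(C=O)CCC(O[Si](C)(C)C(C)(C)C)=C[C@@H]1C(=C)CO[Si](C)(C)C(C)(C)C
F4 | step 5 | tosylhydrazone of F3 | CC(=O)OC[C@]1(/C=N/NS(=O)(=O)c2ccc(C)cc2)CCC(O[Si](C)(C)C(C)(C)C)=C[C@@H]1C(=C)CO[Si](C)(C)C(C)(C)C
F5 | step 5 | 10α-(acetoxymethyl)-10β-methyl-5α-[3-(TBS-oxy)prop-1-en-2-yl]-7-(TBS-oxy)cyclohex-6-ene | CC(=O)OC[C@]1(C)CCC(O[Si](C)(C)C(C)(C)C)=C[C@@H]1C(=C)CO[Si](C)(C)C(C)(C)C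
F6 | step 5 | 10α-(hydroxymethyl)-10β-methyl-5α-[3-(TBS-oxy)prop-1-en-2-yl]-7-(TBS-oxy)cyclohex-6-ene | OC[C@]1(C)CCC(O[Si](C)(C)C(C)(C)C)=C[C@@H]1C(=C)CO[Si](C)(C)C(C)(C)C
F7 | step 8 | 8β-(anilinooxy)-6β-(TBS-oxy) C7 ketone | C=C[C@]1(C)C[C@@H](ONc2ccccc2)C(=O)[C@@H](O[Si](C)(C)C(C)(C)C)[C@@H]1C(=C)CO[Si](C)(C)C(C)(C)C
F8 | step 25 | allyl ester of acid 38 | C=C[C@]1(C)C[C@@H](OC(=O)C(=C)[C@@H](O[Si](C)(C)C(C)(C)C)CO[Si](C)(C)C(C)(C)C)[C@@H](C(=C)C(=O)OCC=C)[C@@H](O[Si](C)(C)C(C)(C)C)[C@@H]1C(=C)CO[Si](C)(C)C(C)(C)C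
F9 | step 25 | allyl ester of the target | C=C[C@]1(C)C[C@@H](OC(=O)C(=C)[C@@H](O)CO)[C@@H](C(=C)C(=O)OCC=C)[C@@H](O)[C@@H]1C(=C)CO
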